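**Retrosynthetic overview**
Numbering: ring C1 (angelate), C2, C3 (CH3), C4 (OH), C5, C6 (chain); chain C7 (CH3), C8, C9 (OAc), C10=C11. The plan rests on the two ring oxygens at C1 and C4, which are cis-1,4 on the cyclohexane, flank C2–C3(CH3) and lie trans to the C6 chain.
Late stage: C4–OH from a C4 ketone (axial-selective hydride); C9–C10 and C9–OAc from a C9 aldehyde and 1-bromo-2-methylprop-1-ene; C1 ester from C1–OH and angelic acid; C3 set by conjugate reduction and equilibration next to the C4 ketone.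
Key disconnection: C1–O and C4–O from a singlet-oxygen [4+2] addition to the C1=C2–C3(CH3)=C4 diene; the peroxide bridge is then opened by base to C1–OH and the C4 enone.
Diene from a dienyl triflate and MeMgBr (iron catalysis), from a 4-alkylcyclohex-2-enone, from an amine-catalysed Michael addition/aldol condensation of an (R)-3-methyl aldehyde with methyl vinyl ketone; the aldehyde from desymmetrised 3-methylglutaric anhydride.
Ring order: the carbocycle closes first (step 6); the temporary 1,2-dioxene ring of the 2,3-dioxabicyclo[2.2.2]octene closes in step 9 and is opened in step 10.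

Key step: step 9

Assumption: the alkaloid catalyst of step 1 and the sulfonamide ligand of step 15 are each available in both antipodal (or pseudoenantiomeric) forms; the forms named are taken to give the (R)-hemiester and the (9R)-carbinol, and the antipode is used if the sense proves opposite. (TBS = tert-butyldimethylsilyl.)

**Step 1**
Reactants: 1 3-methylglutaric anhydride
Product: 2 (R)-5-methoxy-3-methyl-5-oxopentanoic acid
Conditions: MeOH (10 equiv), (DHQ)2AQN (0.2 equiv), Et2O, −40 °C
Reagents that add atoms: methanol, CO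
Why: Cinchona-alkaloid-catalysed desymmetrising alcoholysis of a meso anhydride, in which the chiral tertiary amine directs methanol to one enantiotopic carbonyl and so sets the future C7 methyl centre.

**Step 2**
Reactants: 2 (R)-5-methoxy-3-methyl-5-oxopentanoic acid
Product: 3 methyl (R)-5-hydroxy-3-methylpentanoate
Conditions: BH3·SMe2 (1.1 equiv), THF, 0 °C to rt; MeOH quench; crude used at once
Reagents that add atoms: none
Why: Chemoselective borane reduction of a carboxylic acid beside a methyl ester (through the acyloxyborane) leaves the stereocentre untouched, and immediate silylation forestalls lactonisation.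

**Step 3**
Reactants: 3 methyl (R)-5-hydroxy-3-methylpentanoate
Product: 4 methyl (R)-5-(TBSO)-3-methylpentanoate
Conditions: TBSCl (1.1 equiv), imidazole (2 equiv), DMF, 0 °C to rt
Reagents that add atoms: tert-butyldimethylsilyl chloride, CC(C)(C)[Si](C)(C)Cl
Why: Standard imidazole-promoted silylation of a primary alcohol gives an ether that survives all steps up to step 13.

**Step 4**
Reactants: 4 methyl (R)-5-(TBSO)-3-methylpentanoate
Product: 6 (R)-5-(TBSO)-3-methylpentanal, via aluminium hemiacetal 5 (not isolated)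
Conditions: i-Bu2AlH (1.05 equiv), CH2Cl2, −78 °C; aq. potassium sodium tartrate work-up
Reagents that add atoms: none
Why: Partial ester reduction with one equivalent of i-Bu2AlH stops at the tetrahedral aluminium hemiacetal, which is stable at −78 °C and collapses to the aldehyde only on work-up.

**Step 5**
Reactants: 6 (R)-5-(TBSO)-3-methylpentanal; 7 methyl vinyl ketone
Product: 8 (2S)-2-[(2R)-4-(TBSO)butan-2-yl]-5-oxohexanal
Conditions: 7 (1.5 equiv), (S)-2-[methoxy(diphenyl)methyl]pyrrolidine (5 mol%), ethyl 3,4-dihydroxybenzoate (20 mol%), neat, 4 °C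
Reagents that add atoms: none
Why: Enamine-catalysed Michael addition of an aldehyde to an enone, in which the (E)-enamine is attacked on the face away from the diphenyl(methoxy)methyl group, so that C6 is set (S) under catalyst control whatever the bias of the resident C7 centre.

**Step 6**
Reactants: 8 (2S)-2-[(2R)-4-(TBSO)butan-2-yl]-5-oxohexanal
Product: 10 (4S)-4-[(2R)-4-(TBSO)butan-2-yl]cyclohex-2-en-1-one, via aldol 9 (not isolated)
Conditions: LiOH (0.2 equiv), i-PrOH, rt
Reagents that add atoms: none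
Why: Intramolecular aldol condensation of the methyl ketone enolate onto the aldehyde (six-membered ring, closing stage of a Robinson-type annulation) followed by E1cB dehydration, under base mild enough to leave the C6 centre intact.

**Step 7**
Reactants: 10 (4S)-4-[(2R)-4-(TBSO)butan-2-yl]cyclohex-2-en-1-one
Product: 12 (4S)-4-[(2R)-4-(TBSO)butan-2-yl]cyclohexa-1,5-dien-1-yl trifluoromethanesulfonate, via lithium dienolate 11 (not isolated)
Conditions: LiN(SiMe3)2 (1.1 equiv), THF, −78 °C; then PhNTf2 (1.15 equiv), −78 to 0 °C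
Reagents that add atoms: N-phenylbis(trifluoromethanesulfonimide), O=S(=O)(N(c1ccccc1)S(=O)(=O)C(F)(F)F)C(F)(F)F
Why: Kinetic deprotonation of the enone at the α' carbon gives the cross-conjugated dienolate, whose O-sulfonylation (enol triflate formation) fixes the 1,3-diene without touching the γ-hydrogen at C6.

**Step 8**
Reactants: 12 (4S)-4-[(2R)-4-(TBSO)butan-2-yl]cyclohexa-1,5-dien-1-yl trifluoromethanesulfonate
Product: 13 (5S)-5-[(2R)-4-(TBSO)butan-2-yl]-2-methylcyclohexa-1,3-diene
Conditions: MeMgBr (1.5 equiv), Fe(acac)3 (5 mol%), THF/NMP, −30 to 0 °C; used without storage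
Reagents that add atoms: methylmagnesium bromide, C[Mg]Br
Why: Iron-catalysed Kumada-type coupling of an alkenyl triflate with a methyl Grignard reagent is fast at low temperature and offers a methyl group no β-hydride pathway, so the diene position and C6 are preserved.

**Step 9**
Reactants: 13 (5S)-5-[(2R)-4-(TBSO)butan-2-yl]-2-methylcyclohexa-1,3-diene
Product: 14 (1S,4R,7S)-7-[(2R)-4-(TBSO)butan-2-yl]-5-methyl-2,3-dioxabicyclo[2.2.2]oct-5-ene
Conditions: O2 (1 atm, bubbling), 5,10,15,20-tetraphenylporphyrin (H2TPP, 0.5 mol%), white-light irradiation, CH2Cl2, −78 °C; cold chromatography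
Reagents that add atoms: dioxygen, O=O
Why: Energy transfer from the photoexcited porphyrin gives singlet oxygen, which adds suprafacially to the ring-locked s-cis diene C1=C2–C3(CH3)=C4 in a concerted [4+2] cycloaddition, the reaction type by which α-phellandrene and α-terpinene give their endoperoxides. The six-membered 1,2-dioxene ring closes by cycloaddition, C1–O and C4–O forming in one event, and this makes the 2,3-dioxabicyclo[2.2.2]oct-5-ene. C1 and C4 must be cis to each other because the addition is suprafacial, and their sense is set by approach of oxygen to the diene face opposite the branched C6 substituent, which lies over one face of the neighbouring terminus C1. The step needs facial selectivity and [4+2] selectivity over the ene reaction: the first rests only on the C6 branch and is expected to be moderate, hence −78 °C and chromatographic removal of the syn adduct; the second is favoured by the cisoid diene and by the absence of any isolated alkene in the silyl ether chain.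

**Step 10**
Reactants: 14 (1S,4R,7S)-7-[(2R)-4-(TBSO)butan-2-yl]-5-methyl-2,3-dioxabicyclo[2.2.2]oct-5-ene
Product: 15 (4S,5S)-4-hydroxy-2-methyl-5-[(2R)-4-(TBSO)butan-2-yl]cyclohex-2-en-1-one
Conditions: Et3N (1.5 equiv), CH2Cl2, 0 °C to rt, short reaction time
Reagents that add atoms: none
Why: Kornblum–DeLaMare rearrangement, in which the amine removes the bridgehead C4 hydrogen (flanked by C5H2 and the C3 methyl, whereas C1–H sits beside the branched C6 methine) with O–O cleavage, giving the C4 enone and the C1 alcohol with C1 unchanged.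

**Step 11**
Reactants: 15 (4S,5S)-4-hydroxy-2-methyl-5-[(2R)-4-(TBSO)butan-2-yl]cyclohex-2-en-1-one
Product: 18 (2S,4R,5S)-4-hydroxy-2-methyl-5-[(2R)-4-(TBSO)butan-2-yl]cyclohexan-1-one, via copper enolate 16 (not isolated), via C3-epimeric ketone 17 (not isolated)
Conditions: [(Ph3P)CuH]6 (0.35 equiv), H2O (5 equiv), benzene, rt; then DBU (0.2 equiv), CH2Cl2, rt
Reagents that add atoms: none
Why: Copper hydride conjugate reduction (Stryker reduction) saturates the enone without hydrogenolysis of the allylic C1–O bond, and base equilibration next to the C4 ketone then places the C3 methyl equatorial, cis to the C1 oxygen, in the chair fixed by the equatorial C1 and C6 substituents.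

**Step 12**
Reactants: 18 (2S,4R,5S)-4-hydroxy-2-methyl-5-[(2R)-4-(TBSO)butan-2-yl]cyclohexan-1-one; 19 angelic acid
Product: 21 (1R,2S,5S)-2-[(2R)-4-(TBSO)butan-2-yl]-5-methyl-4-oxocyclohexyl (2Z)-2-methylbut-2-enoate, via mixed anhydride 20 (not isolated)
Conditions: 19 (2 equiv), 2,4,6-trichlorobenzoyl chloride (2 equiv), Et3N (2.2 equiv), toluene, rt; then 18, 75 °C
Reagents that add atoms: none
Why: Yamaguchi-type esterification through the angelic 2,4,6-trichlorobenzoic mixed anhydride, run without a nucleophilic catalyst, transfers the (Z)-2-methylbut-2-enoyl group without isomerisation to the tiglate.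

**Step 13**
Reactants: 21 (1R,2S,5S)-2-[(2R)-4-(TBSO)butan-2-yl]-5-methyl-4-oxocyclohexyl (2Z)-2-methylbut-2-enoate
Product: 22 (1R,2S,5S)-2-[(2R)-4-hydroxybutan-2-yl]-5-methyl-4-oxocyclohexyl (2Z)-2-methylbut-2-enoate
Conditions: HF·pyridine, pyridine/THF, 0 °C to rt
Reagents that add atoms: none
Why: Buffered fluoride cleavage of a primary silyl ether under non-basic conditions spares the angelate and the epimerisable ketone.

**Step 14**
Reactants: 22 (1R,2S,5S)-2-[(2R)-4-hydroxybutan-2-yl]-5-methyl-4-oxocyclohexyl (2Z)-2-methylbut-2-enoate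
Product: 23 (1R,2S,5S)-5-methyl-4-oxo-2-[(2R)-4-oxobutan-2-yl]cyclohexyl (2Z)-2-methylbut-2-enoate
Conditions: Dess–Martin periodinane (1.3 equiv), NaHCO3, CH2Cl2, 0 °C to rt; used directly
Reagents that add atoms: none
Why: Dess–Martin oxidation of a primary alcohol under buffered, near-neutral conditions gives the C9 aldehyde without aldol reaction with the C4 ketone or epimerisation.

**Step 15**
Reactants: 23 (1R,2S,5S)-5-methyl-4-oxo-2-[(2R)-4-oxobutan-2-yl]cyclohexyl (2Z)-2-methylbut-2-enoate; 24 1-bromo-2-methylprop-1-ene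
Product: 26 (1R,2S,5S)-2-[(2R,4R)-4-hydroxy-6-methylhept-5-en-2-yl]-5-methyl-4-oxocyclohexyl (2Z)-2-methylbut-2-enoate, via alkenylchromium 25 (not isolated)
Conditions: 24 (3 equiv), CrCl2 (4 equiv), (S)-N-[2-(4-isopropyl-4,5-dihydrooxazol-2-yl)-6-methylphenyl]methanesulfonamide (4.4 equiv), Et3N (8 equiv), NiCl2 (5 mol%), THF, rt
Reagents that add atoms: none
Why: Asymmetric Nozaki–Hiyama–Kishi coupling, in which nickel-catalysed activation of the alkenyl bromide and transmetalation give an alkenyl species of trivalent chromium bound to the chiral sulfonamide ligand, which adds to the aldehyde only (not to the C4 ketone or the esters) and sets C9 under ligand control.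

**Step 16**
Reactants: 26 (1R,2S,5S)-2-[(2R,4R)-4-hydroxy-6-methylhept-5-en-2-yl]-5-methyl-4-oxocyclohexyl (2Z)-2-methylbut-2-enoate
Product: 27 (1R,2S,5S)-2-[(2R,4R)-4-acetoxy-6-methylhept-5-en-2-yl]-5-methyl-4-oxocyclohexyl (2Z)-2-methylbut-2-enoate
Conditions: Ac2O (1.5 equiv), pyridine, DMAP (5 mol%), CH2Cl2, 0 °C to rt
Reagents that add atoms: acetic anhydride, CC(=O)OC(C)=O
Why: Nucleophile-catalysed acylation of the only free hydroxyl proceeds with retention at C9, the C4 oxygen being still masked as the ketone.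

**Step 17**
Reactants: 27 (1R,2S,5S)-2-[(2R,4R)-4-acetoxy-6-methylhept-5-en-2-yl]-5-methyl-4-oxocyclohexyl (2Z)-2-methylbut-2-enoate
Product: 28 (1R,2S,4R,5S)-2-[(2R,4R)-4-acetoxy-6-methylhept-5-en-2-yl]-4-hydroxy-5-methylcyclohexyl (2Z)-2-methylbut-2-enoate
Conditions: LiBH(s-Bu)3 (1.1 equiv), THF, −78 °C; AcOH quench at −78 °C
Reagents that add atoms: none
Why: The bulky trialkylborohydride attacks the cyclohexanone from the equatorial direction to give the axial C4 alcohol cis to the equatorial C3 methyl, while the hindered angelate and the acetate should be left alone at −78 °C with a slight excess of reagent.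

**Compound list**
1 | 3-methylglutaric anhydride | CC1CC(=O)OC(=O)C1 | starting material
2 | (R)-5-methoxy-3-methyl-5-oxopentanoic acid | COC(=O)C[C@H](C)CC(O)=O | intermediate
3 | methyl (R)-5-hydroxy-3-methylpentanoate | COC(=O)C[C@H](C)CCO | intermediate
4 | methyl (R)-5-(tert-butyldimethylsilyloxy)-3-methylpentanoate | COC(=O)C[C@H](C)CCO[Si](C)(C)C(C)(C)C | intermediate
5 | diisobutylaluminium hemiacetal of 4 (hemiacetal carbon undefined) | COC(O[Al](CC(C)C)CC(C)C)C[C@H](C)CCO[Si](C)(C)C(C)(C)C | intermediate (not isolated)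
6 | (R)-5-(tert-butyldimethylsilyloxy)-3-methylpentanal | O=CC[C@H](C)CCO[Si](C)(C)C(C)(C)C | intermediate
7 | methyl vinyl ketone | CC(=O)C=C | starting material
8 | (2S)-2-[(2R)-4-(tert-butyldimethylsilyloxy)butan-2-yl]-5-oxohexanal | CC(=O)CC[C@H](C=O)[C@H](C)CCO[Si](C)(C)C(C)(C)C | intermediate
9 | (4S)-3-hydroxy-4-[(2R)-4-(tert-butyldimethylsilyloxy)butan-2-yl]cyclohexan-1-one (carbinol epimers) | O=C1CC[C@H](C(O)C1)[C@H](C)CCO[Si](C)(C)C(C)(C)C | intermediate (not isolated)
10 | (4S)-4-[(2R)-4-(tert-butyldimethylsilyloxy)butan-2-yl]cyclohex-2-en-1-one | O=C1CC[C@H](C=C1)[C@H](C)CCO[Si](C)(C)C(C)(C)C | intermediate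
11 | lithium (4S)-4-[(2R)-4-(tert-butyldimethylsilyloxy)butan-2-yl]cyclohexa-1,5-dien-1-olate | [Li]OC1=CC[C@H](C=C1)[C@H](C)CCO[Si](C)(C)C(C)(C)C | intermediate (not isolated)
12 | (4S)-4-[(2R)-4-(tert-butyldimethylsilyloxy)butan-2-yl]cyclohexa-1,5-dien-1-yl trifluoromethanesulfonate | FC(F)(F)S(=O)(=O)OC1=CC[C@H](C=C1)[C@H](C)CCO[Si](C)(C)C(C)(C)C | intermediate
13 | (5S)-5-[(2R)-4-(tert-butyldimethylsilyloxy)butan-2-yl]-2-methylcyclohexa-1,3-diene | CC1=CC[C@H](C=C1)[C@H](C)CCO[Si](C)(C)C(C)(C)C | intermediate (key-step precursor)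
14 | (1S,4R,7S)-7-[(2R)-4-(tert-butyldimethylsilyloxy)butan-2-yl]-5-methyl-2,3-dioxabicyclo[2.2.2]oct-5-ene (peroxide anti to the chain) | O2[C@@H]1C=C(C)[C@H](O2)C[C@H]1[C@H](C)CCO[Si](C)(C)C(C)(C)C | intermediate (key-step product)
15 | (4S,5S)-4-hydroxy-2-methyl-5-[(2R)-4-(tert-butyldimethylsilyloxy)butan-2-yl]cyclohex-2-en-1-one | O[C@@H]1C=C(C)C(=O)C[C@H]1[C@H](C)CCO[Si](C)(C)C(C)(C)C | intermediate
16 | copper enolate of 18 (monovalent copper, phosphine ligands omitted) | O[C@@H]1CC(C)=C(O[Cu])C[C@H]1[C@H](C)CCO[Si](C)(C)C(C)(C)C | intermediate (not isolated)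
17 | (2R,4R,5S)-4-hydroxy-2-methyl-5-[(2R)-4-(tert-butyldimethylsilyloxy)butan-2-yl]cyclohexan-1-one (C3 epimer from kinetic protonation) | O[C@@H]1C[C@@H](C)C(=O)C[C@H]1[C@H](C)CCO[Si](C)(C)C(C)(C)C | intermediate (not isolated)
18 | (2S,4R,5S)-4-hydroxy-2-methyl-5-[(2R)-4-(tert-butyldimethylsilyloxy)butan-2-yl]cyclohexan-1-one | O[C@@H]1C[C@H](C)C(=O)C[C@H]1[C@H](C)CCO[Si](C)(C)C(C)(C)C | intermediate
19 | angelic acid, (2Z)-2-methylbut-2-enoic acid | C/C=C(/C)C(O)=O | starting material
20 | (2Z)-2-methylbut-2-enoic 2,4,6-trichlorobenzoic anhydride | C/C=C(/C)C(=O)OC(=O)c1c(Cl)cc(Cl)cc1Cl | intermediate (not isolated)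
21 | (1R,2S,5S)-2-[(2R)-4-(tert-butyldimethylsilyloxy)butan-2-yl]-5-methyl-4-oxocyclohexyl (2Z)-2-methylbut-2-enoate | C/C=C(/C)C(=O)O[C@@H]1C[C@H](C)C(=O)C[C@H]1[C@H](C)CCO[Si](C)(C)C(C)(C)C | intermediate
22 | (1R,2S,5S)-2-[(2R)-4-hydroxybutan-2-yl]-5-methyl-4-oxocyclohexyl (2Z)-2-methylbut-2-enoate | C/C=C(/C)C(=O)O[C@@H]1C[C@H](C)C(=O)C[C@H]1[C@H](C)CCO | intermediate
23 | (1R,2S,5S)-5-methyl-4-oxo-2-[(2R)-4-oxobutan-2-yl]cyclohexyl (2Z)-2-methylbut-2-enoate | C/C=C(/C)C(=O)O[C@@H]1C[C@H](C)C(=O)C[C@H]1[C@H](C)CC=O | intermediate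
24 | 1-bromo-2-methylprop-1-ene | CC(C)=CBr | starting material
25 | (2-methylprop-1-enyl)chromium dichloride (trivalent chromium, ligand omitted) | CC(C)=C[Cr](Cl)Cl | intermediate (not isolated)
26 | (1R,2S,5S)-2-[(2R,4R)-4-hydroxy-6-methylhept-5-en-2-yl]-5-methyl-4-oxocyclohexyl (2Z)-2-methylbut-2-enoate | C/C=C(/C)C(=O)O[C@@H]1C[C@H](C)C(=O)C[C@H]1[C@H](C)C[C@H](C=C(C)C)O | intermediate
27 | (1R,2S,5S)-2-[(2R,4R)-4-acetoxy-6-methylhept-5-en-2-yl]-5-methyl-4-oxocyclohexyl (2Z)-2-methylbut-2-enoate | C/C=C(/C)C(=O)O[C@@H]1C[C@H](C)C(=O)C[C@H]1[C@H](C)C[C@H](C=C(C)C)OC(C)=O | intermediate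
28 | (1R,2S,4R,5S)-2-[(2R,4R)-4-acetoxy-6-methylhept-5-en-2-yl]-4-hydroxy-5-methylcyclohexyl (2Z)-2-methylbut-2-enoate (CNP0237033.1) | C/C=C(/C)C(=O)O[C@@H]1C[C@H](C)[C@H](O)C[C@H]1[C@H](C)C[C@H](C=C(C)C)OC(C)=O | target

**Step count**
Total: 17 steps. Longest linear sequence: 17 steps (1 to 28); 7, 19 and 24 are commercial and enter in steps 5, 12 and 15.

**Steps most likely to fail**

Step 9 (photooxygenation). Oxygen may add in part to the face syn to the C6 branch, and hydrogen abstraction along the ene pathway or aromatisation of the diene may lower the yield of 14. The fallback sets out from 13 and returns at 18. It replaces facial control in the cycloaddition by an invertive substitution at C1, so that the syn adduct is also used.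
- The syn endoperoxide (1R,4S,7S)-7-[(2R)-4-(TBSO)butan-2-yl]-5-methyl-2,3-dioxabicyclo[2.2.2]oct-5-ene F1, separated from 14, would be opened with Et3N as in step 10 to the C1-epimeric hydroxy enone (4R,5S)-4-hydroxy-2-methyl-5-[(2R)-4-(TBSO)butan-2-yl]cyclohex-2-en-1-one F2.
- Reduction with [(Ph3P)CuH]6 and equilibration as in step 11 would give the axial-hydroxy ketone (2S,4S,5S)-4-hydroxy-2-methyl-5-[(2R)-4-(TBSO)butan-2-yl]cyclohexan-1-one F3.
- Mitsunobu inversion (PPh3, diisopropyl azodicarboxylate, 4-nitrobenzoic acid, toluene) would give (1R,2S,5S)-2-[(2R)-4-(TBSO)butan-2-yl]-5-methyl-4-oxocyclohexyl 4-nitrobenzoate F4, and K2CO3 in MeOH would then release 18.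
- Since C4 is a ketone at this stage and C3 is under thermodynamic control, C1 is the only centre in which the two series differ.

Step 10 (peroxide opening). Deprotonation may also occur at C1–H and give the regioisomeric C1 ketone, and long contact with base may isomerise the γ-hydroxy enone to the 1,4-diketone. The fallback sets out from 14 and returns at 15. It separates O–O cleavage from oxidation.
- Thiourea in MeOH would reduce the peroxide to the cis-enediol (1R,4S,5S)-2-methyl-5-[(2R)-4-(TBSO)butan-2-yl]cyclohex-2-ene-1,4-diol F5.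
- Mono-oxidation with TEMPO and PhI(OAc)2 in CH2Cl2, a bulky oxoammonium oxidant, should then select the C4 carbinol (next to C5H2) over the C1 carbinol beside the branched C6 substituent.

Step 15 (C9 carbinol). Ligand control at C9 may be incomplete, activation of the trisubstituted alkenyl bromide may be slow, and the keto aldehyde may undergo aldol side reactions on long exposure. The fallback sets out from 23 and returns at 27. It gives up reagent control and makes the sequence stereoconvergent.
- Ligand-free coupling (CrCl2, NiCl2 cat., DMSO, rt) would give 26 together with its epimer (1R,2S,5S)-2-[(2R,4S)-4-hydroxy-6-methylhept-5-en-2-yl]-5-methyl-4-oxocyclohexyl (2Z)-2-methylbut-2-enoate F6, which would be separated by chromatography.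
- 26 would be acetylated as in step 16, and F6 would be converted into 27 by Mitsunobu inversion with acetic acid (PPh3, diisopropyl azodicarboxylate, THF, 0 °C).

**Further compounds**
F1 | step 9 | (1R,4S,7S)-7-[(2R)-4-(tert-butyldimethylsilyloxy)butan-2-yl]-5-methyl-2,3-dioxabicyclo[2.2.2]oct-5-ene (peroxide syn to the chain) | O2[C@H]1C=C(C)[C@@H](O2)C[C@H]1[C@H](C)CCO[Si](C)(C)C(C)(C)C
F2 | step 9 | (4R,5S)-4-hydroxy-2-methyl-5-[(2R)-4-(tert-butyldimethylsilyloxy)butan-2-yl]cyclohex-2-en-1-one | O[C@H]1C=C(C)C(=O)C[C@H]1[C@H](C)CCO[Si](C)(C)C(C)(C)C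
F3 | step 9 | (2S,4S,5S)-4-hydroxy-2-methyl-5-[(2R)-4-(tert-butyldimethylsilyloxy)butan-2-yl]cyclohexan-1-one | O[C@H]1C[C@H](C)C(=O)C[C@H]1[C@H](C)CCO[Si](C)(C)C(C)(C)C
F4 | step 9 | (1R,2S,5S)-2-[(2R)-4-(tert-butyldimethylsilyloxy)butan-2-yl]-5-methyl-4-oxocyclohexyl 4-nitrobenzoate | O=C(O[C@@H]1C[C@H](C)C(=O)C[C@H]1[C@H](C)CCO[Si](C)(C)C(C)(C)C)c1ccc(cc1)[N+](=O)[O-]
F5 | step 10 | (1R,4S,5S)-2-methyl-5-[(2R)-4-(tert-butyldimethylsilyloxy)butan-2-yl]cyclohex-2-ene-1,4-diol | O[C@@H]1C=C(C)[C@H](O)C[C@H]1[C@H](C)CCO[Si](C)(C)C(C)(C)C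
F6 | step 15 | (1R,2S,5S)-2-[(2R,4S)-4-hydroxy-6-methylhept-5-en-2-yl]-5-methyl-4-oxocyclohexyl (2Z)-2-methylbut-2-enoate | C/C=C(/C)C(=O)O[C@@H]1C[C@H](C)C(=O)C[C@H]1[C@H](C)C[C@@H](C=C(C)C)O
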